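## Structural features

The target is a xenicane-type diterpenoid. A 3,4-dihydro-2H-pyran (C1 acetal carbon, O2, C3=C4 enol ether) is trans-fused through C4a and C11a to a nine-membered carbocycle (C5 to C11). That ring carries a trans-7,8-epoxide with a methyl group on C7 and an exocyclic methylene on C11. C4 bears a five-carbon arm: the C12 acetoxy carbinol, a methylene and an E-trisubstituted enoate methyl ester.

Three stereocentres (C1, C11a, C4a) are contiguous on the pyran, with the C1 acetate trans to the C11a–C11 bond and the two ring-fusion bonds trans to each other. C7 and C8 lie across the medium ring, and C12 is exocyclic with no neighbouring sp3 centre to direct it.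

The fragile groups are the anomeric acetate, the electron-rich enol ether (ionisable at C1 and, through C3=C4, at C12) and the epoxide, which lies across the ring from the methylene in a caryophyllene-oxide-like arrangement and is acid-labile. During the synthesis, every ketone at C11 is also sensitive, because it has the acetal carbon C1 in its β-position.

The real difficulty is the strained E-cyclononene with its trans ring fusion, and after that the order of the late redox and acylation steps.

The key step uses two facts. C9 is allylic to C7=C8, and C10 is α to C11, the carbon that must later carry the methylene. A C11 ketone with a C10 sulfone therefore makes C10 a soft carbanion, and a C9 carbonate makes C9 the open terminus of a π-allyl unit. The pyran ring with its C4 ester carbon (the future C12) and the C4a stereocentre is already present in the iridoid 1.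

## Logic of the disconnections

32 ⇒ 31. The two acetate C–O bonds (at C1 and C12) are cut together. They are the most labile groups, so they are made last under non-acidic conditions. The gain is that no earlier step has to tolerate an acyloxy acetal. The demand is that acylation of the equilibrating lactol fixes C1 with the acetate trans to the C11a–C11 bond.

31 ⇒ 27 + 29. The C12–C13 bond is cut (with the two O–Si bonds of 30). This removes the whole side arm and the C12 stereocentre in one operation and leaves an aldehyde conjugated to the enol ether. The forward step must attack the γ-carbon of 29 and one face of the aldehyde under reagent control, without acid that would open the epoxide.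

27 ⇒ 26 ⇒ 25. No skeletal bond is cut; C12 is taken back to the ester oxidation level. The ester deactivates the enol ether through all earlier steps and comes from 1. The demand is a hydride reduction and an allylic oxidation that leave the epoxide and the silyl acetal alone.

25 ⇒ 24. The two epoxide C–O bonds are cut. Epoxidation is placed while the enol ether is still a push–pull acrylate, so only the strained C7=C8 bond is nucleophilic. The demand is attack on the correct face of the E olefin.

24 ⇒ 23 ⇒ 22. The C1–O bond is exchanged (silyl ether back to lactol back to methyl acetal). The only acidic step of the endgame is thus placed before the epoxide exists and while the acetal-bearing ring is ester-stabilised. The demand is that the E-cyclononene and the methylene survive dilute aqueous acid.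

22 ⇒ 21. The C11=CH2 bond is cut to a ketone. The ketone is what made C10 acidic for ring closure. The demand is a non-basic methylenation of a hindered ketone whose α-carbon C11a is a stereocentre.

21 ⇒ 20. The C10–S bond is restored. The sulfone is a traceless activating group. The demand is a reduction that forms the enolate only on the C10 side.

20 ⇒ 19 (key). The C9–C10 ring bond is cut, opening the nine-membered ring to a pyran with two arms. This is the largest simplification of the plan. The demand is closure at C9 rather than C7, with retention of the E olefin.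

19 ⇒ 16 + 17, then 16 ⇒ 15 ⇒ 14. The C10–S bond and the carbonate C–O bond are cut. The two primary oxygens at C9 and C10 are told apart by two different silyl groups. The demand is that the sulfinate displaces at C10 without touching the allylic carbonate.

14 ⇒ 12. No bond is cut; C11a is inverted (with loss of one silyl group). The cis arrangement is what 1 provides. The demand is that equilibration through the C11 ketone favours the trans arms and that the β-acetal survives it.

12 ⇒ 6 + 10. The C6–C7 bond is cut between an sp3 and an sp2 carbon. This divides the chain into a chiral-pool iodide and a four-carbon alkenyl iodide. The demand is a coupling that tolerates a ketone and keeps the olefin geometry.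

10 ⇒ 8 ⇒ 7. The C–I and C–H bonds across the alkyne are cut. The demand is syn addition with the metal on the methyl-bearing carbon, so that the iodide is E.

6 ⇒ 5 ⇒ 4 ⇒ 3. C6 and C11 are reconnected as the cyclopentene double bond. Oxidative scission of this ring liberates both arms at the correct oxidation levels. The demand is selectivity for this olefin over the acrylate, and for the aldehyde over the ketone.

3 ⇒ 2 ⇒ 1. Only protecting groups are removed: the methyl acetal at C1 and the silyl ether on the primary hydroxyl.

29 ⇒ 28. The O–Si bond is cut; γ-deprotonation of the enoate gives the dienolate.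

## Other disconnections considered

Alternative 1: The cuts are C4a–C5 and C11a–C11 on a five-membered ketone that is only later turned into the pyran.
- Forward step: rhodium-catalysed asymmetric 1,4-addition (for example [Rh(OH)(cod)]2 with BINAP) of the vinylborane A3 to the enone A2, then aldol reaction of the boron enolate with the iodo-alkenal A4, giving A1.
- In its favour: C4a and C11a are set trans in one catalytic operation from achiral materials, because the enolate is trapped anti to the new vinyl group. On this point it is better than the chosen plan, where C11a depends on an equilibrium. The later closure of C6–C7 (hydroboration of the vinyl group, intramolecular Suzuki coupling) would be comparable in risk to the Tsuji–Trost closure.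
- Against it here: A1 contains no pyran. Oxygen would have to be inserted between the carbonyl carbon and the unsubstituted α-carbon, against the normal migratory preference of a Baeyer–Villiger reaction, so an enol-ether cleavage and recyclisation would be needed. C1 would then have to be brought to the acetal level and the C12 carbon attached at C4.
- Comparison: on mechanism the key step is as reliable as the early steps of the chosen plan. On structure it delivers less, since 1 already holds the complete pyran with the C12 carbon. On step economy it is expected to be longer.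

Alternative 2: The cuts are C4a–C11a and O2–C1, that is, the pyran ring itself.
- Forward step: inverse-demand hetero-Diels–Alder reaction of the alkylidene formylacetate A6 with the E enol ether A7 under a Cu(OTf)2–bis(oxazoline) catalyst, giving A5.
- In its favour: it is the most convergent plan. One step forms the ring and C1, C11a and C4a; an endo transition state with the E enol ether gives the all-trans pattern, including the C1 methoxy group. It is therefore better than the chosen plan on control of C11a and C1, and it needs no degradation of a carbocycle. The C4 ester is retained, which equals the chosen plan.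
- Against it here: A6 is a 2-formylacrylate, prone to polymerisation and to isomerisation at the alkylidene bond. Its two carbonyl groups can both bind copper and either oxygen could become the ring oxygen. Enantioselectivity is less secure than for the keto ester heterodienes on which this catalysis rests. A5 still lacks the nine-membered ring: the C10–C11 closure remains and needs redox changes at both termini.
- Comparison: on stereocontrol it is better. On the ring closure it is at best equal and leaves the hard step unsolved. On step count it is probably similar, because A6 needs its own synthesis of the E-trisubstituted chain.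

Alternative 3: The cuts are C4–C4a and C1–C11a on a preformed nine-membered dienone A9.
- Forward step: copper-catalysed asymmetric conjugate addition (for example CuBr·SMe2 with a chiral ferrocenyl diphosphine) of the 2-propenyl Grignard reagent A10 to the Z enone of A9, and trapping of the magnesium enolate with formaldehyde A11, giving A8.
- Correction: A8 is taken with the E C7=C8 bond that the trans-epoxide of the target demands. A Z ring olefin at this position could not lead to the target.
- In its favour: the medium ring is made early on a simple substrate, so no precious late intermediate faces a nine-membered closure. This is a real advantage over the chosen plan. The trans relationship at C4a/C11a from anti trapping is equal to or better than an epimerisation.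
- Against it here: A9 itself (an E-trisubstituted olefin and a Z enone in one nine-membered ring) is not a simple compound, so the hardest problem is moved rather than solved. Its E-cyclononene is planar-chiral and conformationally mobile. Alkenyl Grignard additions to medium-ring enones are less developed than alkyl additions. A8 is far from the dihydropyran acetal: C1 is at the alcohol level next to a ketone, and C3 and C12 must be differentiated and oxidised.
- Comparison: on ring strain management it is better. On structure and mechanism it is less secure. On step economy it is equal at best.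

Key step: step 13

Assumption: in the seco intermediates 13 to 19 and in 20 to 22 the C1 methyl acetal is drawn with the methoxy group trans to the C11a substituent. Its configuration is not relied on, because C1 becomes a lactol in step 16 and is fixed only in step 23. Compounds 23 to 27, 30 and 31 are drawn as single C1 epimers although mixtures are expected.

Remark: the alkenyl iodide must be the E isomer (iodine trans to the oxygenated carbon). Hydroalumination–iodination of 7 would give the Z isomer, so hydrozirconation–iodination is used.

Remark: the primary hydroxyl of 1 is silylated before the oxidative cleavage, because periodate would cleave an α-hydroxy ketone. The base-mediated inversion of C11a is placed after the aldehyde and the iodide have been consumed, because both would react with the C10 enolate within the molecule.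

## Route

Step 1
Reactants: 1 genipin
Product: 2 1-O-methylgenipin (C1 methyl acetal)
Conditions: MeOH, CSA (5 mol%), rt
Reagents that add atoms: methanol, CO
Why: Acid-catalysed acetalisation of the lactol; the vinylogous carbonate keeps the ring intact, and methanol is chosen so that every later alkoxide or acid exchange at C1 and at the ester is degenerate.

Step 2
Reactants: 2 1-O-methylgenipin
Product: 3 TBDPS ether of 2 at the primary allylic hydroxyl
Conditions: TBDPSCl, imidazole, DMF, 0 °C → rt
Reagents that add atoms: tert-butyl(chloro)diphenylsilane, CC(C)(C)[Si](Cl)(c1ccccc1)c1ccccc1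
Why: Standard silylation of the only hydroxyl group; the TBDPS group survives periodate, methoxide and the acid that later removes a TBS group.

Step 3
Reactants: 3 TBDPS ether
Product: 4 cis keto aldehyde (CH2CHO on C4a and COCH2OTBDPS on C11a)
Conditions: OsO4 (2 mol%), NaIO4 (4 equiv), 2,6-lutidine, dioxane/H2O 3:1, rt
Reagents that add atoms: osmium tetroxide, O=[Os](=O)(=O)=O; sodium periodate, [Na+].[O-]I(=O)(=O)=O
Why: Lemieux–Johnson oxidation; OsO4 dihydroxylates the isolated trisubstituted cyclopentene in preference to the push–pull β-alkoxyacrylate, and periodate cleaves the diol. No stereocentre is touched, so the arms stay cis as in 1.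

Step 4
Reactants: 4 cis keto aldehyde
Product: 5 cis hydroxy ketone (primary alcohol at C6)
Conditions: LiAlH(OtBu)3 (1.1 equiv), THF, −78 °C
Reagents that add atoms: none
Why: Chemoselective hydride reduction; the hindered alkoxyaluminium hydride reduces the aldehyde much faster than the α-branched ketone and leaves the vinylogous carbonate alone.

Step 5
Reactants: 5 cis hydroxy ketone
Product: 6 cis keto iodide (CH2CH2I on C4a)
Conditions: I2, PPh3, imidazole, CH2Cl2, 0 °C
Reagents that add atoms: iodine, II
Why: Appel-type iodination of the primary alcohol under neutral conditions; any cyclic hemiketal of 5 reacts through its open form.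

Step 6
Reactants: 7 but-2-yn-1-ol
Product: 8 TBS ether of but-2-yn-1-ol
Conditions: TBSCl, imidazole, CH2Cl2, rt
Reagents that add atoms: tert-butyl(chloro)dimethylsilane, CC(C)(C)[Si](C)(C)Cl
Why: Routine silylation; the ether is needed for a clean hydrozirconation and for the later distinction from the TBDPS ether.

Step 7
Reactants: 8 TBS ether of but-2-yn-1-ol
Product: 10 (E)-3-iodobut-2-enyl TBS ether, via alkenylzirconocene chloride 9 (not isolated)
Conditions: Cp2Zr(H)Cl (1.3 equiv), THF, rt → 40 °C; then I2, 0 °C
Reagents that add atoms: iodine, II
Why: Hydrozirconation–iodination; syn addition of Zr–H followed by equilibration with a slight excess of reagent places zirconium on the methyl-bearing carbon. Iodinolysis with retention then gives the E iodide (iodine trans to CH2O).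

Step 8
Reactants: 6 cis keto iodide; 10 (E)-3-iodobut-2-enyl TBS ether
Product: 12 cis coupled ketone (E chain CH2CH2C(CH3)=CHCH2OTBS on C4a), via alkylzinc iodide 11 (not isolated)
Conditions: Zn dust, LiCl, THF, 35 °C; then 10, PdCl2(dppf) (5 mol%), THF, rt → 45 °C
Reagents that add atoms: none
Why: Negishi sp3–sp2 coupling; zinc insertion into the primary iodide tolerates the ketone, ester and acetal. The alkenyl iodide couples with retention of geometry, and the wide-bite-angle diphosphine limits β-hydride loss.

Step 9
Reactants: 12 cis coupled ketone
Product: 14 trans keto allylic alcohol (C11a inverted and C9 hydroxyl free), via trans silyl ether 13 (not isolated)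
Conditions: NaOMe (0.3 equiv), MeOH, 0 °C → rt; then CSA (1 equiv), 0 °C
Reagents that add atoms: none
Why: Base-mediated epimerisation α to the C11 ketone, under thermodynamic control. In the trans isomer the C4a chain can sit pseudoaxial, away from the C4 ester, with the acyl group anti to it, whereas the cis isomer forces a gauche pair. Any loss of methanol across C1–C11a is reversed in methanol, and the acidic methanol that follows re-equilibrates the acetal and cleaves only the primary TBS ether.

Step 10
Reactants: 14 trans keto allylic alcohol
Product: 15 allylic methyl carbonate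
Conditions: ClCO2Me, pyridine, CH2Cl2, 0 °C
Reagents that add atoms: methyl chloroformate, COC(=O)Cl
Why: Acylation of the only free hydroxyl; the carbonate is placed after the methoxide step, which it would not survive.

Step 11
Reactants: 15 allylic methyl carbonate
Product: 16 α-hydroxy ketone (C10 hydroxyl free)
Conditions: HF·pyridine, pyridine, THF, 0 °C → rt
Reagents that add atoms: none
Why: Buffered fluoride cleavage of the TBDPS ether; carbonate, acetal and the β-alkoxy ketone are stable to these near-neutral conditions.

Step 12
Reactants: 16 α-hydroxy ketone; 17 sodium benzenesulfinate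
Product: 19 β-keto sulfone allylic carbonate (cyclisation precursor), via keto mesylate 18 (not isolated)
Conditions: MsCl, Et3N, CH2Cl2, −20 °C; aqueous work-up; then PhSO2Na, Bu4NI (cat.), DMF, rt
Reagents that add atoms: none
Why: SN2 displacement at the activated α-keto carbon by the sulfur of the sulfinate (S-alkylation). Without palladium the allylic carbonate does not ionise and is left intact.

Step 13
Reactants: 19 β-keto sulfone allylic carbonate
Product: 20 bicyclic β-keto sulfone (nine-membered ring closed and one C10 epimer drawn)
Conditions: Pd(PPh3)4 (10 mol%), THF, 65 °C, syringe-pump addition to 0.002 M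
Reagents that add atoms: none
Why: Zerovalent palladium adds oxidatively to the allylic carbonate with loss of CO2, giving a π-allyl complex of divalent palladium and methoxide, which deprotonates the β-keto sulfone; the soft C10 carbanion then attacks the unsubstituted C9 terminus on the face opposite the metal (Tsuji–Trost allylic alkylation, used as a macrocyclisation of the kind known for sulfone-stabilised carbanions and medium rings). The nine-membered carbocycle closes in the endo mode (9-endo with respect to the allyl unit, so C7, C8 and C9 all end up in the ring); the competing 7-exo attack at C7 would create a quaternary carbon and is blocked by the C7 methyl group. No lasting stereocentre is created: C10 forms as sulfone epimers that converge in step 14, and C1, C4a and C11a are spectators. The step needs C- rather than O-alkylation, C9 rather than C7 attack, retention of the E olefin and cyclisation rather than oligomerisation. O-Allylation is reversible under the catalyst and the regiochemistry is set by the methyl group. The complex formed from the E carbonate carries the ring chain syn and could isomerise only through an unfavourable tertiary σ-allyl at C7, and high dilution with the trans-disposed arms on the half-chair pyran favours the intramolecular path. Base appears only as the carbonate ionises, which protects the β-alkoxy ketone from elimination.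

Step 14
Reactants: 20 bicyclic β-keto sulfone
Product: 21 bicyclic C11 ketone
Conditions: SmI2 (3 equiv), THF/MeOH, −78 °C
Reagents that add atoms: none
Why: Reductive desulfonylation of an α-sulfonyl ketone by single-electron transfer. The samarium enolate forms only across C10–C11 and is protonated by methanol, so C11a is not touched and the C10 epimers converge.

Step 15
Reactants: 21 bicyclic C11 ketone
Product: 22 C11 methylene diene ester
Conditions: Zn, CH2Br2, TiCl4, THF/CH2Cl2, 0 °C → rt
Reagents that add atoms: dibromomethane, BrCBr
Why: Takai–Lombardo methylenation; the non-basic gem-dimetallic reagent converts enolisable ketones without epimerising the α-centre or eliminating the β-methoxy group, and it prefers the ketone to the conjugated ester.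

Step 16
Reactants: 22 C11 methylene diene ester
Product: 23 C1 lactol
Conditions: 1 M aq. HCl, THF, 0 °C → rt
Reagents that add atoms: water, O
Why: Acid-catalysed acetal hydrolysis, the reverse of step 1. It is placed here because the ester-stabilised lactol stays ring-closed, no ketone remains next to C11a, and the epoxide is not yet present.

Step 17
Reactants: 23 C1 lactol
Product: 24 C1 TBS lactol ether
Conditions: TBSCl, imidazole, DMF, 0 °C → rt
Reagents that add atoms: tert-butyl(chloro)dimethylsilane, CC(C)(C)[Si](C)(C)Cl
Why: Silylation of the lactol hydroxyl; the silyl acetal withstands hydride, MnO2 and peracid and is later removed by fluoride, so the endgame needs no acid.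

Step 18
Reactants: 24 C1 TBS lactol ether
Product: 25 (7S,8S)-epoxide
Conditions: mCPBA (1.05 equiv), NaHCO3, CH2Cl2, −20 °C
Reagents that add atoms: 3-chloroperoxybenzoic acid, OOC(=O)c1cccc(Cl)c1
Why: Prilezhaev epoxidation; the strained E-trisubstituted olefin is far more nucleophilic than the 1,1-disubstituted methylene or the ester-deactivated enol ether. Attack on the exposed face of the preferred ring conformer is expected to give the 7S,8S isomer, by analogy with the trans-fused methylene-E-cyclononene of caryophyllene, which is the same ring system in the mirror-image sense.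

Step 19
Reactants: 25 (7S,8S)-epoxide
Product: 26 C12 allylic alcohol
Conditions: iBu2AlH (2.5 equiv), CH2Cl2, −78 °C; aq. potassium sodium tartrate
Reagents that add atoms: none
Why: Hydride reduction of the conjugated ester to the primary alcohol; at −78 °C the trisubstituted epoxide and the silyl acetal are not attacked.

Step 20
Reactants: 26 C12 allylic alcohol
Product: 27 C12 aldehyde
Conditions: MnO2, CH2Cl2, rt
Reagents that add atoms: none
Why: Selective oxidation of the allylic alcohol under neutral heterogeneous conditions; it restores conjugation to the enol ether, which again protects the pyran.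

Step 21
Reactants: 28 methyl tiglate
Product: 29 1-methoxy-2-methyl-1-(trimethylsilyloxy)buta-1,3-diene
Conditions: LiN(iPr)2, THF/DMPU, −78 °C; then Me3SiCl
Reagents that add atoms: chlorotrimethylsilane, C[Si](C)(C)Cl
Why: γ-Deprotonation of the enoate and O-silylation give the silyl dienolate; the geometry of the ketene acetal has no consequence because no α-stereocentre is formed.

Step 22
Reactants: 27 C12 aldehyde; 29 1-methoxy-2-methyl-1-(trimethylsilyloxy)buta-1,3-diene
Product: 31 C1,C12 diol (lactol and 12R carbinol with the E enoate arm), via bis-silyl aldol ether 30 (not isolated)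
Conditions: Cu(OTf)2 (10 mol%), (R)-Tol-BINAP (11 mol%), Bu4N[Ph3SiF2] (20 mol%), THF, −78 → −40 °C; then HF·pyridine, pyridine, THF, 0 °C
Reagents that add atoms: none
Why: Catalytic asymmetric vinylogous Mukaiyama aldol reaction through a chiral copper dienolate rather than a strong Lewis acid, so the epoxide and silyl acetal are not exposed to acid. The γ-carbon adds to the Re face of the conjugated aldehyde under control of the bisphosphine, setting 12R; the ligand antipode is used if a model aldehyde shows the opposite sense. The E enoate is the conjugated, more stable geometry, and buffered fluoride then removes both silyl groups.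

Step 23
Reactants: 31 C1,C12 diol
Product: 32 target diacetate CNP0184381.4
Conditions: Ac2O, Et3N, DMAP (cat.), CH2Cl2, 0 °C
Reagents that add atoms: acetic anhydride, CC(=O)OC(C)=O
Why: DMAP-catalysed acetylation of both hydroxyls; the lactol epimers interconvert, and acylation is expected to place the C1 acetate trans to the C11a–C11 bond, the anomerically stabilised orientation. C12 is acylated with retention.

## Compound list

1 | genipin, methyl (1R,4aS,7aS)-1-hydroxy-7-(hydroxymethyl)-1,4a,5,7a-tetrahydrocyclopenta[c]pyran-4-carboxylate | COC(=O)C1=CO[C@H]([C@H]2[C@@H]1CC=C2CO)O | starting material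

2 | 1-O-methylgenipin, methyl (1R,4aS,7aS)-7-(hydroxymethyl)-1-methoxy-1,4a,5,7a-tetrahydrocyclopenta[c]pyran-4-carboxylate | COC(=O)C1=CO[C@H]([C@H]2[C@@H]1CC=C2CO)OC | intermediate

3 | methyl (1R,4aS,7aS)-7-{[tert-butyl(diphenyl)silyl]oxymethyl}-1-methoxy-1,4a,5,7a-tetrahydrocyclopenta[c]pyran-4-carboxylate | COC(=O)C1=CO[C@H]([C@H]2[C@@H]1CC=C2CO[Si](c3ccccc3)(c4ccccc4)C(C)(C)C)OC | intermediate

4 | methyl (2R,3R,4S)-3-{[tert-butyl(diphenyl)silyl]oxyacetyl}-2-methoxy-4-(2-oxoethyl)-3,4-dihydro-2H-pyran-5-carboxylate (arms cis) | O=CC[C@@H]1C(C(=O)OC)=CO[C@@H](OC)[C@@H]1C(=O)CO[Si](c2ccccc2)(c3ccccc3)C(C)(C)C | intermediate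

5 | methyl (2R,3R,4S)-3-{[tert-butyl(diphenyl)silyl]oxyacetyl}-4-(2-hydroxyethyl)-2-methoxy-3,4-dihydro-2H-pyran-5-carboxylate | OCC[C@@H]1C(C(=O)OC)=CO[C@@H](OC)[C@@H]1C(=O)CO[Si](c2ccccc2)(c3ccccc3)C(C)(C)C | intermediate

6 | methyl (2R,3R,4S)-3-{[tert-butyl(diphenyl)silyl]oxyacetyl}-4-(2-iodoethyl)-2-methoxy-3,4-dihydro-2H-pyran-5-carboxylate | ICC[C@@H]1C(C(=O)OC)=CO[C@@H](OC)[C@@H]1C(=O)CO[Si](c2ccccc2)(c3ccccc3)C(C)(C)C | intermediate

7 | but-2-yn-1-ol | CC#CCO | starting material

8 | (but-2-yn-1-yloxy)(tert-butyl)dimethylsilane | CC#CCO[Si](C)(C)C(C)(C)C | intermediate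

9 | chlorobis(cyclopentadienyl)[(E)-4-(tert-butyldimethylsilyloxy)but-2-en-2-yl]zirconium (cyclopentadienyl rings written as σ-bonded) | C/C(=C\CO[Si](C)(C)C(C)(C)C)[Zr](Cl)(C1C=CC=C1)C1C=CC=C1 | intermediate (not isolated)

10 | tert-butyl{[(E)-3-iodobut-2-en-1-yl]oxy}dimethylsilane | C/C(I)=C\CO[Si](C)(C)C(C)(C)C | intermediate

11 | alkylzinc iodide from 6, iodo{2-[(2R,3R,4S)-pyran-4-yl]ethyl}zinc | I[Zn]CC[C@@H]1C(C(=O)OC)=CO[C@@H](OC)[C@@H]1C(=O)CO[Si](c2ccccc2)(c3ccccc3)C(C)(C)C | intermediate (not isolated)

12 | methyl (2R,3R,4S)-4-[(E)-5-(tert-butyldimethylsilyloxy)-3-methylpent-3-enyl]-3-{[tert-butyl(diphenyl)silyl]oxyacetyl}-2-methoxy-3,4-dihydro-2H-pyran-5-carboxylate (arms cis) | CC(C)(C)[Si](C)(C)OC/C=C(\C)CC[C@@H]1C(C(=O)OC)=CO[C@@H](OC)[C@@H]1C(=O)CO[Si](c2ccccc2)(c3ccccc3)C(C)(C)C | intermediate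

13 | methyl (2S,3S,4S)-4-[(E)-5-(tert-butyldimethylsilyloxy)-3-methylpent-3-enyl]-3-{[tert-butyl(diphenyl)silyl]oxyacetyl}-2-methoxy-3,4-dihydro-2H-pyran-5-carboxylate (arms trans) | CC(C)(C)[Si](C)(C)OC/C=C(\C)CC[C@@H]1C(C(=O)OC)=CO[C@H](OC)[C@H]1C(=O)CO[Si](c2ccccc2)(c3ccccc3)C(C)(C)C | intermediate (not isolated)

14 | methyl (2S,3S,4S)-3-{[tert-butyl(diphenyl)silyl]oxyacetyl}-4-[(E)-5-hydroxy-3-methylpent-3-enyl]-2-methoxy-3,4-dihydro-2H-pyran-5-carboxylate | OC/C=C(\C)CC[C@@H]1C(C(=O)OC)=CO[C@H](OC)[C@H]1C(=O)CO[Si](c2ccccc2)(c3ccccc3)C(C)(C)C | intermediate

15 | methyl (2S,3S,4S)-3-{[tert-butyl(diphenyl)silyl]oxyacetyl}-2-methoxy-4-[(E)-5-(methoxycarbonyloxy)-3-methylpent-3-enyl]-3,4-dihydro-2H-pyran-5-carboxylate | COC(=O)OC/C=C(\C)CC[C@@H]1C(C(=O)OC)=CO[C@H](OC)[C@H]1C(=O)CO[Si](c2ccccc2)(c3ccccc3)C(C)(C)C | intermediate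

16 | methyl (2S,3S,4S)-3-(hydroxyacetyl)-2-methoxy-4-[(E)-5-(methoxycarbonyloxy)-3-methylpent-3-enyl]-3,4-dihydro-2H-pyran-5-carboxylate | COC(=O)OC/C=C(\C)CC[C@@H]1C(C(=O)OC)=CO[C@H](OC)[C@H]1C(=O)CO | intermediate

17 | sodium benzenesulfinate | [Na+].[O-]S(=O)c1ccccc1 | starting material

18 | methyl (2S,3S,4S)-2-methoxy-4-[(E)-5-(methoxycarbonyloxy)-3-methylpent-3-enyl]-3-[(methylsulfonyloxy)acetyl]-3,4-dihydro-2H-pyran-5-carboxylate | COC(=O)OC/C=C(\C)CC[C@@H]1C(C(=O)OC)=CO[C@H](OC)[C@H]1C(=O)COS(C)(=O)=O | intermediate (not isolated)

19 | methyl (2S,3S,4S)-2-methoxy-4-[(E)-5-(methoxycarbonyloxy)-3-methylpent-3-enyl]-3-[(phenylsulfonyl)acetyl]-3,4-dihydro-2H-pyran-5-carboxylate | COC(=O)OC/C=C(\C)CC[C@@H]1C(C(=O)OC)=CO[C@H](OC)[C@H]1C(=O)CS(=O)(=O)c1ccccc1 | intermediate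

20 | methyl (1S,4aS,7E,10R,11aS)-1-methoxy-7-methyl-11-oxo-10-(phenylsulfonyl)-1,4a,5,6,9,10,11,11a-octahydrocyclonona[c]pyran-4-carboxylate (C10 epimer drawn) | O=C1[C@H](S(=O)(=O)c3ccccc3)C/C=C(C)/CC[C@@H]2C(C(=O)OC)=CO[C@H](OC)[C@@H]12 | intermediate

21 | methyl (1S,4aS,7E,11aS)-1-methoxy-7-methyl-11-oxo-1,4a,5,6,9,10,11,11a-octahydrocyclonona[c]pyran-4-carboxylate | O=C1CC/C=C(C)/CC[C@@H]2C(C(=O)OC)=CO[C@H](OC)[C@@H]12 | intermediate

22 | methyl (1S,4aS,7E,11aR)-1-methoxy-7-methyl-11-methylidene-1,4a,5,6,9,10,11,11a-octahydrocyclonona[c]pyran-4-carboxylate | C=C1CC/C=C(C)/CC[C@@H]2C(C(=O)OC)=CO[C@H](OC)[C@@H]12 | intermediate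

23 | methyl (4aS,7E,11aR)-1-hydroxy-7-methyl-11-methylidene-1,4a,5,6,9,10,11,11a-octahydrocyclonona[c]pyran-4-carboxylate (lactol, 1S epimer drawn) | C=C1CC/C=C(C)/CC[C@@H]2C(C(=O)OC)=CO[C@H](O)[C@@H]12 | intermediate

24 | methyl (4aS,7E,11aR)-1-(tert-butyldimethylsilyloxy)-7-methyl-11-methylidene-1,4a,5,6,9,10,11,11a-octahydrocyclonona[c]pyran-4-carboxylate (1R epimer drawn) | C=C1CC/C=C(C)/CC[C@@H]2C(C(=O)OC)=CO[C@H](O[Si](C)(C)C(C)(C)C)[C@@H]12 | intermediate

25 | (7S,8S)-7,8-epoxide of 24, methyl (4aS,7S,8S,11aR)-1-(tert-butyldimethylsilyloxy)-7,8-epoxy-7-methyl-11-methylidene-decahydrocyclonona[c]pyran-3-ene-4-carboxylate | C=C1CC[C@@H]2O[C@@]2(C)CC[C@@H]2C(C(=O)OC)=CO[C@H](O[Si](C)(C)C(C)(C)C)[C@@H]12 | intermediate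

26 | [(4aS,7S,8S,11aR)-1-(tert-butyldimethylsilyloxy)-7,8-epoxy-7-methyl-11-methylidene-cyclonona[c]pyran-4-yl]methanol (C3=C4 enol ether retained) | C=C1CC[C@@H]2O[C@@]2(C)CC[C@@H]2C(CO)=CO[C@H](O[Si](C)(C)C(C)(C)C)[C@@H]12 | intermediate

27 | (4aS,7S,8S,11aR)-1-(tert-butyldimethylsilyloxy)-7,8-epoxy-7-methyl-11-methylidene-cyclonona[c]pyran-4-carbaldehyde (C3=C4 enol ether retained) | C=C1CC[C@@H]2O[C@@]2(C)CC[C@@H]2C(C=O)=CO[C@H](O[Si](C)(C)C(C)(C)C)[C@@H]12 | intermediate

28 | methyl tiglate, methyl (E)-2-methylbut-2-enoate | C/C=C(\C)C(=O)OC | starting material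

29 | 1-methoxy-2-methyl-1-(trimethylsilyloxy)buta-1,3-diene (ketene acetal geometry not fixed) | C=CC(C)=C(OC)O[Si](C)(C)C | intermediate

30 | methyl (2E,5R)-5-[(4aS,7S,8S,11aR)-1-(tert-butyldimethylsilyloxy)-7,8-epoxy-7-methyl-11-methylidene-cyclonona[c]pyran-4-yl]-2-methyl-5-(trimethylsilyloxy)pent-2-enoate | C=C1CC[C@@H]2O[C@@]2(C)CC[C@@H]2C([C@@H](C/C=C(\C)C(=O)OC)O[Si](C)(C)C)=CO[C@H](O[Si](C)(C)C(C)(C)C)[C@@H]12 | intermediate (not isolated)

31 | methyl (2E,5R)-5-hydroxy-5-[(4aS,7S,8S,11aR)-1-hydroxy-7,8-epoxy-7-methyl-11-methylidene-cyclonona[c]pyran-4-yl]-2-methylpent-2-enoate (lactol, 1S epimer drawn) | C=C1CC[C@@H]2O[C@@]2(C)CC[C@@H]2C([C@@H](C/C=C(\C)C(=O)OC)O)=CO[C@H](O)[C@@H]12 | intermediate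

32 | CNP0184381.4, methyl (2E,5R)-5-acetoxy-5-[(1R,4aS,7S,8S,11aR)-1-acetoxy-7,8-epoxy-7-methyl-11-methylidene-cyclonona[c]pyran-4-yl]-2-methylpent-2-enoate | C=C1CC[C@@H]2O[C@@]2(C)CC[C@@H]2C([C@@H](C/C=C(\C)C(=O)OC)OC(C)=O)=CO[C@H](OC(C)=O)[C@@H]12 | target

## Step count and least certain steps

Total step count: 23. Longest linear sequence: 20 steps (steps 1 to 5, 8 to 20, 22 and 23, from 1 to 32). Steps 6 and 7 and step 21 prepare the two side fragments.

**Step 13 (key step).** The strain of the E nine-membered ring may make closure slow. Intermolecular alkylation to oligomers, β-hydride loss from the π-allyl complex to a 1,3-diene, or syn/anti isomerisation of the complex followed by closure to the less strained Z ring could then compete.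

Fallback: from 19, K2CO3 in MeOH removes the carbonate to give the β-keto sulfone allylic alcohol F1. CBr4 and PPh3 convert it into the allylic bromide F2. Cs2CO3 in MeCN at high dilution then forms the same C9–C10 bond by direct SN2 displacement by the β-keto sulfone anion. No π-allyl intermediate is involved, so the olefin geometry cannot change. The sequence returns to the route at 20.

**Step 9.** The equilibrium may leave much of the cis isomer. Under methoxide, loss of methanol across C1–C11a or opening of the β-alkoxyacrylate may also compete with clean inversion, because the acetal carbon is β to the ketone.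

Fallback: from 12, DBU in CH2Cl2 is used to eliminate methanol on purpose, giving the 4H-pyranyl ketone F3 (C1=C11a). CSA in MeOH with HC(OMe)3 then adds methanol back under acid catalysis. C11a is protonated under thermodynamic control with no alkoxide present, and the same acid removes the TBS group. The sequence returns at 14. Recovered cis material can be resubmitted.

**Step 22.** The aldehyde is a vinylogous formate and may add the copper dienolate slowly. Attack through the α-carbon of the dienolate, or poor facial selectivity in a mismatched pairing of ligand and substrate, would erode the yield of the 12R γ-adduct.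

Fallback: from 27, the enantiomer of Ipc2B(allyl) that adds to the Re face gives the homoallylic alcohol F4 at −78 °C without any Lewis acid. Cross-metathesis with excess methyl methacrylate (second-generation Hoveyda–Grubbs catalyst, CH2Cl2, 40 °C) gives the δ-hydroxy enoate F5. The excess of methacrylate is meant to outrun ring-closing metathesis onto the C11 methylene. HF·pyridine then removes the silyl group, and the sequence returns at 31.

**Step 18.** Facial selectivity may be poor if the conformer population of the ring differs from the caryophyllene model; a second epoxidation at the methylene is a minor concern.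

Fallback: from 24, the control element is changed from substrate to reagent. A Shi epoxidation is used, with the fructose-derived ketone enantiomer matched to the 7S,8S face, KHSO5 (as 2KHSO5·KHSO4·K2SO4) and K2CO3 in MeCN/dimethoxymethane/H2O at 0 °C. No new compound is involved (F0), and the sequence returns at 25.

**Step 15.** The hindered medium-ring ketone may react slowly, and prolonged contact with the titanium reagent may cause enolisation towards C11a or loss of the β-methoxy group.

Fallback: from 21, Me3SiCH2Li with anhydrous CeCl3 at −78 °C adds to the ketone to give the β-hydroxysilane F6 as C11 epimers. KH in THF then effects syn elimination (Peterson olefination), and the sequence returns at 22.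

## Further compounds

F1 | step 13 | methyl (2S,3S,4S)-4-[(E)-5-hydroxy-3-methylpent-3-enyl]-2-methoxy-3-[(phenylsulfonyl)acetyl]-3,4-dihydro-2H-pyran-5-carboxylate | OC/C=C(\C)CC[C@@H]1C(C(=O)OC)=CO[C@H](OC)[C@H]1C(=O)CS(=O)(=O)c1ccccc1
F2 | step 13 | methyl (2S,3S,4S)-4-[(E)-5-bromo-3-methylpent-3-enyl]-2-methoxy-3-[(phenylsulfonyl)acetyl]-3,4-dihydro-2H-pyran-5-carboxylate | BrC/C=C(\C)CC[C@@H]1C(C(=O)OC)=CO[C@H](OC)[C@H]1C(=O)CS(=O)(=O)c1ccccc1
F3 | step 9 | methyl (4S)-4-[(E)-5-(tert-butyldimethylsilyloxy)-3-methylpent-3-enyl]-5-{[tert-butyl(diphenyl)silyl]oxyacetyl}-4H-pyran-3-carboxylate | CC(C)(C)[Si](C)(C)OC/C=C(\C)CC[C@@H]1C(C(=O)OC)=COC=C1C(=O)CO[Si](c2ccccc2)(c3ccccc3)C(C)(C)C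
F4 | step 22 | (1R)-1-[(4aS,7S,8S,11aR)-1-(tert-butyldimethylsilyloxy)-7,8-epoxy-7-methyl-11-methylidene-cyclonona[c]pyran-4-yl]but-3-en-1-ol | C=C1CC[C@@H]2O[C@@]2(C)CC[C@@H]2C([C@@H](CC=C)O)=CO[C@H](O[Si](C)(C)C(C)(C)C)[C@@H]12
F5 | step 22 | methyl (2E,5R)-5-[(4aS,7S,8S,11aR)-1-(tert-butyldimethylsilyloxy)-7,8-epoxy-7-methyl-11-methylidene-cyclonona[c]pyran-4-yl]-5-hydroxy-2-methylpent-2-enoate | C=C1CC[C@@H]2O[C@@]2(C)CC[C@@H]2C([C@@H](C/C=C(\C)C(=O)OC)O)=CO[C@H](O[Si](C)(C)C(C)(C)C)[C@@H]12
F0 | step 18 | none | none
F6 | step 15 | methyl (1S,4aS,7E,11aR)-11-hydroxy-1-methoxy-7-methyl-11-[(trimethylsilyl)methyl]-1,4a,5,6,9,10,11,11a-octahydrocyclonona[c]pyran-4-carboxylate (C11 epimers) | C[Si](C)(C)CC1(O)CC/C=C(C)/CC[C@@H]2C(C(=O)OC)=CO[C@H](OC)[C@@H]12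
A1 | alternative 1 | trans-2-[(E)-1-hydroxy-5-iodohex-4-enyl]-3-vinylcyclopentan-1-one (one carbinol epimer) | O=C1CC[C@@H](C=C)[C@@H]1[C@H](O)CC/C=C(\C)I
A2 | alternative 1 | cyclopent-2-en-1-one | O=C1C=CCC1
A3 | alternative 1 | B-vinyl-9-borabicyclo[3.3.1]nonane | C=CB1C2CCCC1CCC2
A4 | alternative 1 | (E)-5-iodohex-4-enal | O=CCC/C=C(\C)I
A5 | alternative 2 | methyl (2S,3R,4S)-3-[(tert-butyldimethylsilyloxy)methyl]-2-methoxy-4-[(E)-6-(4-methoxybenzyloxy)-3-methylhex-3-enyl]-3,4-dihydro-2H-pyran-5-carboxylate | COc1ccc(COCC/C=C(\C)CC[C@@H]2C(C(=O)OC)=CO[C@H](OC)[C@H]2CO[Si](C)(C)C(C)(C)C)cc1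
A6 | alternative 2 | methyl (6E)-2-formyl-9-(4-methoxybenzyloxy)-6-methylnona-2,6-dienoate (alkylidene geometry not fixed) | O=CC(C(=O)OC)=CCC/C(C)=C/CCOCc1ccc(OC)cc1
A7 | alternative 2 | tert-butyl{[(E)-3-methoxyprop-2-en-1-yl]oxy}dimethylsilane | CO/C=C/CO[Si](C)(C)C(C)(C)C
A8 | alternative 3 | trans-(6E)-3-[3-(tert-butyldimethylsilyloxy)prop-1-en-2-yl]-2-(hydroxymethyl)-6-methylcyclonon-6-en-1-one | C1C(=O)[C@H](CO)[C@@H](C(=C)CO[Si](C)(C)C(C)(C)C)CC/C(C)=C/C1
A9 | alternative 3 | (2Z,6E)-6-methylcyclonona-2,6-dien-1-one | O=C1/C=C\CC/C(C)=C/CC1
A10 | alternative 3 | [3-(tert-butyldimethylsilyloxy)prop-1-en-2-yl]magnesium bromide | C=C([Mg]Br)CO[Si](C)(C)C(C)(C)C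
A11 | alternative 3 | formaldehyde | C=O
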